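The constants used here come from no measurement; the result is computed.

Four flasks compete for target.

    substrate + target → side product C (k1 = 0.13 L mol⁻¹ s⁻¹, Ea1 = 67.0 kJ mol⁻¹)
    substrate + partner → target (k2 = 0.020 L mol⁻¹ s⁻¹, Ea2 = 81.0 kJ mol⁻¹)
    2 substrate → side product B (k3 = 0.085 L mol⁻¹ s⁻¹, Ea3 = 69.0 kJ mol⁻¹)
    substrate → side product A (k4 = 3.9 × 10⁻⁴ s⁻¹, Ea4 = 116 kJ mol⁻¹)
    partner → decomposed reagent (k5 = 7.8 × 10⁻⁴ s⁻¹, Ea5 = 116 kJ mol⁻¹)
    (constants at 80 °C)

the same everywhere: time 25 min

| charge | substrate | partner | temperature | remark |
|---|---|---|---|---|
| south | 10 mM | 18.0 mM (fed, over 15 min) | 80 °C | all else is in the flask from the start; the feed brings no volume worth counting |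
| north | 10 mM (fed, over 15 min) | 18.0 mM | 80 °C | all else is in the flask from the start; the feed brings no volume worth counting |
| south-east | 10 mM | 18.0 mM | 80 °C | everything together at the start |
| west | 10 mM | 18.0 mM (fed, over 15 min) |  | the addition at 50 °C, then warmed to 80 °C; the feed brings no volume worth counting |

- a species is counted by the substrate in it: one side product B or side product C counts as two
- for a step with 2 of a species take k times the square, and two of it per event
- the list of constants is for 80 °C, to be carried to other temperatures by the activation energies

* the flask that comes out highest in share of target in target plus side product A, or "all alike" when all lie within 1.5 percentage points (south / north / south-east / west / all alike)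
* share of target in target plus side product A at the end, south
* share of target in target plus side product A at the end, north
* share of target in target plus side product A at the end, south-east
* share of target in target plus side product A at the end, west

Partner is charged at 1.80 times the substrate, yet this excess buys little. The selectivity factor S is the rate constant of the step to target times the full partner charge, divided by the rate constant of the step to side product A, and it comes to 0.923, below one. With f the mean partner, as a fraction of its charge, over the stretch when side product A forms, the curve is replaced by its mean and the share of target is reckoned as Sf/(1+Sf). The step to side product C is not counted and the curve is replaced by a plain mean, so the figure is an estimate and no bound.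

South seems to hold an advantage over south-east. By decay alone, south has 71.9% of its partner at the end of the feed, more than the 49.6% in south-east. The mean nevertheless runs the other way. South climbs from zero along a ramp bent by decay, so its mean over the feed is 0.401 of the charge, and the decaying tail after the feed averages 0.799 of the end value. Over the whole run this gives f = 0.470, less than the 0.589 of south-east.

In north, substrate arrives on average at 7.50 min into partner already decaying, so counting from there gives 0.481. Cooling slows the step to side product A more than the step to target, so west is counted from the warming onward, with f = 0.799. The estimates are then: south 30.3%, north 30.7%, south-east 35.2%, west 42.4%. The highest is west.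

The forecast gives 22%, 25%, 30% and 38% for south, north, south-east and west, and names west, whose cool feed “spares substrate and partner almost entirely”.

The flasks read 20.8%, 24.6%, 29.2% and 37.9% in that order, each lower than its estimate . In west, during the cold feed, the step to side product B ran while substrate stood at 83.5%, leaving side product B at 14.5% and side product A at 0.820% by 15.0 min. After warming, the steps to target and side product A ran while partner fell from 98.5% to 58.0%, and S with the mean of those readings gives 41.9%. The south neighbour charged with 2.5 mM of substrate, whose estimate holds no substrate term, kept partner at 44.0% and read 25.5%, under 30.3%.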